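**Retrosynthetic overview**
1. Ring C is made last. The three MOM ethers fall in the final step, the 3-hydroxy-4-pyranone comes from an Algar–Flynn–Oyamada oxidation of a 2'-hydroxychalcone, and the chalcone comes from a Claisen–Schmidt union of a ring A acetophenone with a ring B chromane aldehyde.
2. Ring A piece: the C8 1,1-dimethylallyl group comes from an aromatic Claisen rearrangement of the symmetric 4-O-prenyl ether of 2,4,6-trihydroxyacetophenone.
3. Ring B piece: one norbornene-relayed palladium domino reaction (Catellani type) on a monocyclic 2-iodobenzoate closes the dihydropyran ring. It joins ring carbon C5' to the terminal CH2 of an O4'-bound CMe2CH2CH2Br chain and, in the same operation, puts the prenyl group on the neighbouring C6'.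
4. Enabling feature: in ring B the four contiguous carbons C1' (carbonyl substituent), C6' (prenyl), C5' (pyran CH2) and C4' (pyran O) are the blocked-ortho, ipso, free-ortho and tether-anchor positions of such a relay. An iodide on C6' can therefore hand palladium over to C5'–H, while the ether oxygen on C4' holds the electrophilic chain within reach.
5. Order of ring formation: rings A and B are bought, the dihydropyran ring closes in step 7, and ring C closes in step 14.

Key step: step 7

Remark on the chemistry: flavonoid numbering is used, with ring B numbered so that C3' carries OH, C4' the pyran oxygen, C5' the pyran CH2 and C6' the prenyl group. The target has no stereocentre, and the stereocentres of transient intermediates are racemic and are erased again.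

**Route**

Step 1
Reactants: 1 2-methylbut-3-en-2-ol
Product: 3 tert-butyl 2-methylbut-3-en-2-yl carbonate, via lithium alkoxide 2 (not isolated)
Conditions: n-BuLi, THF, 0 °C; then Boc2O, 0 °C to rt
Reagents that add atoms: di-tert-butyl dicarbonate, CC(C)(C)OC(=O)OC(=O)OC(C)(C)C
Why: Acylation of the lithium alkoxide 2 of a tertiary allylic alcohol with Boc2O (mixed carbonate formation) should give the ionisable allyl donor needed for step 2.

Step 2
Reactants: 4 methyl 3,4-dihydroxybenzoate; 3 tert-butyl 2-methylbut-3-en-2-yl carbonate
Product: 5 methyl 3-hydroxy-4-[(2-methylbut-3-en-2-yl)oxy]benzoate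
Conditions: Pd(PPh3)4 (5 mol%), 3 (1.0 equiv.), THF, 0–5 °C
Reagents that add atoms: none
Why: Tsuji–Trost O-allylation: ionisation of 3 by zerovalent palladium gives the 1,1-dimethylallylpalladium cation and tert-butoxide, the latter deprotonates the more acidic 4-OH (para to the ester), and in the cold this phenoxide should attack the more substituted allyl terminus under kinetic control, so that one equivalent of 3 should give the tertiary ether at O4 only.

Step 3
Reactants: 5 methyl 3-hydroxy-4-[(2-methylbut-3-en-2-yl)oxy]benzoate
Product: 6 methyl 3-(methoxymethoxy)-4-[(2-methylbut-3-en-2-yl)oxy]benzoate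
Conditions: MOMCl, i-Pr2NEt, CH2Cl2, 0 °C to rt
Reagents that add atoms: chloromethyl methyl ether, COCCl
Why: Standard acetal protection (O-alkylation with MOMCl) masks the remaining phenol, which would otherwise displace the bromide in step 7, and the low temperature keeps the tertiary allyl aryl ether from an early Claisen rearrangement.

Step 4
Reactants: 6 methyl 3-(methoxymethoxy)-4-[(2-methylbut-3-en-2-yl)oxy]benzoate
Product: 8 methyl 4-[(4-hydroxy-2-methylbutan-2-yl)oxy]-3-(methoxymethoxy)benzoate, via B-alkyl-9-BBN adduct 7 (not isolated)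
Conditions: 9-BBN, THF, 0 °C to rt; then 30% H2O2, aq. NaOAc, 0 °C to rt
Reagents that add atoms: hydrogen peroxide, OO
Why: Brown hydroboration-oxidation: 9-BBN should place boron only on the terminal carbon of the monosubstituted alkene next to the quaternary centre and ignores ester and acetal, and acetate-buffered peroxide spares the methyl ester.

Step 5
Reactants: 8 methyl 4-[(4-hydroxy-2-methylbutan-2-yl)oxy]-3-(methoxymethoxy)benzoate
Product: 9 methyl 4-[(4-bromo-2-methylbutan-2-yl)oxy]-3-(methoxymethoxy)benzoate
Conditions: CBr4, PPh3, CH2Cl2, 0 °C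
Reagents that add atoms: carbon tetrabromide, BrC(Br)(Br)Br
Why: Appel reaction, a neutral SN2 bromination of the primary alcohol that leaves the acid-sensitive tertiary aryl ether and the MOM acetal untouched.

Step 6
Reactants: 9 methyl 4-[(4-bromo-2-methylbutan-2-yl)oxy]-3-(methoxymethoxy)benzoate
Product: 10 methyl 4-[(4-bromo-2-methylbutan-2-yl)oxy]-2-iodo-5-(methoxymethoxy)benzoate
Conditions: NIS (1.2 equiv.), CF3CO2H (0.3 equiv.), MeCN, 0 °C to rt, dark
Reagents that add atoms: N-iodosuccinimide, O=C1CCC(=O)N1I
Why: Electrophilic aromatic iodination, which in 3,4-dialkoxybenzoates goes para to the 3-alkoxy group, here para to OMOM, because O4 is conjugated with the para ester and its bulky tertiary alkyl group shields the other open site, while only catalytic acid is present so that both acid-labile ethers should survive.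

Step 7
Reactants: 10 methyl 4-[(4-bromo-2-methylbutan-2-yl)oxy]-2-iodo-5-(methoxymethoxy)benzoate; 11 4,4,5,5-tetramethyl-2-(3-methylbut-2-en-1-yl)-1,3,2-dioxaborolane
Product: 14 methyl 8-(methoxymethoxy)-2,2-dimethyl-5-(3-methylbut-2-en-1-yl)chromane-6-carboxylate, via aryl-norbornyl palladacycle 12 (not isolated), via chromanylpalladium bromide 13 (not isolated)
Conditions: Pd(OAc)2 (10 mol%), P(2-furyl)3 (22 mol%), norbornene (4 equiv.), Cs2CO3 (3 equiv.), H2O (5 equiv.), MeCN (0.02 M), 85 °C, 11 (2 equiv.) added by syringe pump
Reagents that add atoms: none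
Why: Proposed new method: zerovalent palladium should insert into the carbon–iodine bond of 10, norbornene should insert on its exo face and carbonate-assisted C–H palladation at the only free ortho carbon (the CH between the iodine-bearing and the ether-bearing carbons) should give palladacycle 12, whose divalent palladium then adds the tethered primary carbon–bromine bond oxidatively, after which C(sp2)–C(sp3) reductive elimination from the tetravalent centre forms the aryl–CH2 bond. This closes the dihydropyran as a six-membered ring in an exo-tet sense at the CH2Br carbon, through a seven-membered palladacyclic transition structure that the gem-dimethyl group (Thorpe–Ingold effect) and high dilution favour over intermolecular alkylation. With both positions beside the norbornyl-bearing carbon now substituted (the ester-bearing carbon and the carbon with the new CH2), norbornene is expelled by beta-carbon elimination to give 13, which is intercepted by Suzuki–Miyaura transmetalation with 11 and reductive elimination, placing the prenyl group on the former iodide carbon. The closest known reaction types are the Catellani domino reaction with intramolecular ortho-alkylation by an O-tethered alkyl halide (terminated by a Heck reaction), the Catellani ortho-alkylation terminated by Suzuki coupling with arylboronic acids, and the linear-selective Suzuki prenylation of simple aryl halides with 11, so that only the allylboronate as terminating partner is new. No stereocentre is formed. The step needs (a) relay before termination, secured by excess norbornene, slow addition of 11 and the unimolecular alkylation, (b) site selectivity, secured because only one ortho C–H exists, and (c) linear instead of branched prenyl transfer, secured by the two ortho substituents of 13, which should force bond formation at the unhindered CH2 terminus of the allyl ligand, while an ester rather than an aldehyde or a nitrile stands at C1 because it neither adds 11 nor inserts into an alkylpalladium bond.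

Step 8
Reactants: 14 methyl 8-(methoxymethoxy)-2,2-dimethyl-5-(3-methylbut-2-en-1-yl)chromane-6-carboxylate
Product: 15 [8-(methoxymethoxy)-2,2-dimethyl-5-(3-methylbut-2-en-1-yl)chroman-6-yl]methanol
Conditions: i-Bu2AlH (2.5 equiv.), CH2Cl2, −78 °C to 0 °C
Reagents that add atoms: none
Why: Hydride reduction of the aromatic ester with i-Bu2AlH, which leaves the trisubstituted alkene, the MOM acetal and the chromane ether untouched.

Step 9
Reactants: 15 [8-(methoxymethoxy)-2,2-dimethyl-5-(3-methylbut-2-en-1-yl)chroman-6-yl]methanol
Product: 16 8-(methoxymethoxy)-2,2-dimethyl-5-(3-methylbut-2-en-1-yl)chromane-6-carbaldehyde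
Conditions: activated MnO2, CH2Cl2, rt
Reagents that add atoms: none
Why: Selective heterogeneous oxidation of an electron-rich benzylic alcohol with MnO2 stops at the aldehyde and does not touch the prenyl group.

Step 10
Reactants: 17 1-(2,4,6-trihydroxyphenyl)ethanone; 18 3-methylbut-2-en-1-ol
Product: 19 1-{2,6-dihydroxy-4-[(3-methylbut-2-en-1-yl)oxy]phenyl}ethanone
Conditions: PPh3, DIAD, THF, 0 °C to rt
Reagents that add atoms: none
Why: Mitsunobu etherification: only the most acidic, non-chelated 4-OH should be engaged, and the neutral conditions avoid the C-alkylation that phloroglucinol-type phenoxides show with prenyl halides.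

Step 11
Reactants: 19 1-{2,6-dihydroxy-4-[(3-methylbut-2-en-1-yl)oxy]phenyl}ethanone
Product: 21 1-[2,4,6-trihydroxy-3-(2-methylbut-3-en-2-yl)phenyl]ethanone, via ortho-dienone 20 (not isolated)
Conditions: PhNEt2, 185 °C, sealed tube, argon
Reagents that add atoms: none
Why: Aromatic Claisen rearrangement: the [3,3] shift inverts the allyl unit and so delivers the 1,1-dimethylallyl group, the two ortho positions of 19 are equivalent by symmetry so that only one product is possible, the acetyl-blocked para position rules out a follow-up Cope shift, and dienone 20 tautomerises to the phenol.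

Step 12
Reactants: 21 1-[2,4,6-trihydroxy-3-(2-methylbut-3-en-2-yl)phenyl]ethanone
Product: 22 1-[2-hydroxy-4,6-bis(methoxymethoxy)-3-(2-methylbut-3-en-2-yl)phenyl]ethanone
Conditions: MOMCl (2.1 equiv.), i-Pr2NEt, CH2Cl2, 0 °C
Reagents that add atoms: chloromethyl methyl ether, COCCl
Why: Selective MOM protection: the free 4-OH and the less hindered 6-OH should react, while the OH wedged between the acetyl group and the quaternary carbon stays as the chelated phenol that later becomes O1.

Step 13
Reactants: 22 1-[2-hydroxy-4,6-bis(methoxymethoxy)-3-(2-methylbut-3-en-2-yl)phenyl]ethanone; 16 8-(methoxymethoxy)-2,2-dimethyl-5-(3-methylbut-2-en-1-yl)chromane-6-carbaldehyde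
Product: 23 (E)-1-[2-hydroxy-4,6-bis(methoxymethoxy)-3-(2-methylbut-3-en-2-yl)phenyl]-3-[8-(methoxymethoxy)-2,2-dimethyl-5-(3-methylbut-2-en-1-yl)chroman-6-yl]prop-2-en-1-one
Conditions: KOH (aq.), EtOH, rt
Reagents that add atoms: none
Why: Claisen–Schmidt (crossed aldol) condensation of a methyl ketone with a non-enolisable aldehyde, in which E1cB loss of water gives the conjugated E-alkene.

Step 14
Reactants: 23 the (E)-chalcone of step 13
Product: 25 3-hydroxy-5,7-bis(methoxymethoxy)-2-[8-(methoxymethoxy)-2,2-dimethyl-5-(3-methylbut-2-en-1-yl)chroman-6-yl]-8-(2-methylbut-3-en-2-yl)-4H-chromen-4-one, via trans-dihydroflavonol 24 (not isolated)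
Conditions: 30% H2O2, 2 M NaOH, MeOH, 0 °C to rt
Reagents that add atoms: hydrogen peroxide, OO
Why: Algar–Flynn–Oyamada reaction: alkaline H2O2 oxygenates only the electron-poor enone, the 2'-phenoxide closes ring C at the benzylic beta carbon to give dihydroflavonol 24, excess oxidant dehydrogenates 24 to the flavonol, and the isolated electron-rich alkenes are inert to nucleophilic peroxide.

Step 15
Reactants: 25 the tris-MOM flavonol of step 14
Product: 26 Broussoflavonol E
Conditions: 3 M HCl, MeOH, 50 °C
Reagents that add atoms: none
Why: Acid-catalysed acetal methanolysis removes the three MOM groups under conditions commonly tolerated by prenylated flavonoids, since the prenyl group has no neighbouring phenol to cyclise onto and the monosubstituted alkene of the 1,1-dimethylallyl group is slow to protonate.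

**Compound list**
1 | 2-methylbut-3-en-2-ol | C=CC(C)(C)O | starting material
2 | lithium 2-methylbut-3-en-2-olate (not isolated) | C=CC(C)(C)[O-].[Li+] | intermediate
3 | tert-butyl 2-methylbut-3-en-2-yl carbonate | C=CC(C)(C)OC(=O)OC(C)(C)C | intermediate
4 | methyl 3,4-dihydroxybenzoate | COC(=O)c1ccc(O)c(O)c1 | starting material
5 | methyl 3-hydroxy-4-[(2-methylbut-3-en-2-yl)oxy]benzoate | COC(=O)c1ccc(OC(C)(C)C=C)c(O)c1 | intermediate
6 | methyl 3-(methoxymethoxy)-4-[(2-methylbut-3-en-2-yl)oxy]benzoate | COC(=O)c1ccc(OC(C)(C)C=C)c(OCOC)c1 | intermediate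
7 | B-alkyl-9-BBN adduct of 6 (not isolated) | COC(=O)c1ccc(OC(C)(C)CCB2C3CCCC2CCC3)c(OCOC)c1 | intermediate
8 | methyl 4-[(4-hydroxy-2-methylbutan-2-yl)oxy]-3-(methoxymethoxy)benzoate | COC(=O)c1ccc(OC(C)(C)CCO)c(OCOC)c1 | intermediate
9 | methyl 4-[(4-bromo-2-methylbutan-2-yl)oxy]-3-(methoxymethoxy)benzoate | COC(=O)c1ccc(OC(C)(C)CCBr)c(OCOC)c1 | intermediate
10 | methyl 4-[(4-bromo-2-methylbutan-2-yl)oxy]-2-iodo-5-(methoxymethoxy)benzoate | COC(=O)c1cc(OCOC)c(OC(C)(C)CCBr)cc1I | intermediate
11 | 4,4,5,5-tetramethyl-2-(3-methylbut-2-en-1-yl)-1,3,2-dioxaborolane (prenylboronic acid pinacol ester) | CC(C)=CCB1OC(C)(C)C(C)(C)O1 | starting material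
12 | five-membered aryl-norbornyl palladacycle (exo-cis, racemic, phosphine ligands omitted, not isolated) | COC(=O)c1cc(OCOC)c(OC(C)(C)CCBr)c2[Pd][C@@H]3[C@H]4CC[C@H](C4)[C@@H]3c12 | intermediate
13 | [6-(methoxycarbonyl)-8-(methoxymethoxy)-2,2-dimethylchroman-5-yl]palladium bromide (phosphine ligands omitted, not isolated) | COC(=O)c1cc(OCOC)c2OC(C)(C)CCc2c1[Pd]Br | intermediate
14 | methyl 8-(methoxymethoxy)-2,2-dimethyl-5-(3-methylbut-2-en-1-yl)chromane-6-carboxylate | COC(=O)c1cc(OCOC)c2OC(C)(C)CCc2c1CC=C(C)C | intermediate
15 | [8-(methoxymethoxy)-2,2-dimethyl-5-(3-methylbut-2-en-1-yl)chroman-6-yl]methanol | OCc1cc(OCOC)c2OC(C)(C)CCc2c1CC=C(C)C | intermediate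
16 | 8-(methoxymethoxy)-2,2-dimethyl-5-(3-methylbut-2-en-1-yl)chromane-6-carbaldehyde | O=Cc1cc(OCOC)c2OC(C)(C)CCc2c1CC=C(C)C | intermediate
17 | 1-(2,4,6-trihydroxyphenyl)ethanone | CC(=O)c1c(O)cc(O)cc1O | starting material
18 | 3-methylbut-2-en-1-ol | CC(C)=CCO | starting material
19 | 1-{2,6-dihydroxy-4-[(3-methylbut-2-en-1-yl)oxy]phenyl}ethanone | CC(=O)c1c(O)cc(OCC=C(C)C)cc1O | intermediate
20 | 4-acetyl-3,5-dihydroxy-6-(2-methylbut-3-en-2-yl)cyclohexa-2,4-dien-1-one (racemic, not isolated) | CC(=O)C1=C(O)C(C(C)(C)C=C)C(=O)C=C1O | intermediate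
21 | 1-[2,4,6-trihydroxy-3-(2-methylbut-3-en-2-yl)phenyl]ethanone | CC(=O)c1c(O)cc(O)c(C(C)(C)C=C)c1O | intermediate
22 | 1-[2-hydroxy-4,6-bis(methoxymethoxy)-3-(2-methylbut-3-en-2-yl)phenyl]ethanone | CC(=O)c1c(OCOC)cc(OCOC)c(C(C)(C)C=C)c1O | intermediate
23 | (E)-chalcone from 22 and 16 | C=CC(C)(C)c1c(OCOC)cc(OCOC)c(C(=O)/C=C/c2cc(OCOC)c3OC(C)(C)CCc3c2CC=C(C)C)c1O | intermediate
24 | trans-3-hydroxyflavanone (2R*,3R*, racemic, one enantiomer drawn, not isolated) | CC(C)=CCc1c2CCC(C)(C)Oc2c(OCOC)cc1[C@@H]3[C@H](C(=O)c4c(OCOC)cc(OCOC)c(C(C)(C)C=C)c4O3)O | intermediate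
25 | 3-hydroxy-5,7-bis(methoxymethoxy)-2-[8-(methoxymethoxy)-2,2-dimethyl-5-(3-methylbut-2-en-1-yl)chroman-6-yl]-8-(2-methylbut-3-en-2-yl)-4H-chromen-4-one | C=CC(C)(C)c1c(OCOC)cc(OCOC)c2c(=O)c(O)c(-c3cc(OCOC)c4OC(C)(C)CCc4c3CC=C(C)C)oc12 | intermediate
26 | Broussoflavonol E | C=CC(C)(C)c1c(O)cc(O)c2c(=O)c(O)c(-c3cc(O)c4c(c3CC=C(C)C)CCC(C)(C)O4)oc12 | target

**Step count**
Total step count: 15. Longest linear sequence: 12 steps (steps 1–9, then 13–15).

**Steps most likely to fail**

Step 7. The prenyl group may be transferred before the norbornene relay is complete. It may also be delivered through its branched terminus, or 13 may be protodepalladated. The fallback uses known chemistry and separates ring closure from prenylation. It sets out from 10. The same norbornene-mediated intramolecular ortho-alkylation is run with a hydride source as terminator (Pd(OAc)2, P(2-furyl)3, norbornene, Cs2CO3, HCO2Na, DMF, 90 °C; Catellani alkylation with hydride termination). This should give methyl 8-(methoxymethoxy)-2,2-dimethylchromane-6-carboxylate F1. Iodination para to the MOM ether (NIS, catalytic CF3CO2H, MeCN) should give methyl 5-iodo-8-(methoxymethoxy)-2,2-dimethylchromane-6-carboxylate F2. An ordinary Suzuki–Miyaura prenylation with 11 (Pd(dppf)Cl2, K2CO3, THF, H2O, 70 °C) comes back to the route at 14.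

Step 14. The hindered phenoxide may attack the alpha instead of the beta carbon. This five-membered ring closure leads into the aurone series and is favoured by the 6'-alkoxy group and by the ortho-substituted ring B. The fallback separates epoxidation from cyclisation and runs the cyclisation under acid. It sets out from 23.
- MOMCl and NaH in DMF should give the tetra-MOM chalcone F3.
- Weitz–Scheffer epoxidation (H2O2, NaOH, MeOH) should give the racemic trans-epoxide F4.
- HCl in MeOH at 50 °C removes all four MOM groups. The freed 2'-OH should then open the epoxide at the benzylic carbon, whose cationic character is stabilised by the electron-rich ring B, to give the racemic trans-dihydroflavonol F5.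
- Base-catalysed aerobic dehydrogenation (O2, pyridine, 90 °C) erases both stereocentres and comes back to the route at 26.

Step 12. The two ortho-hydroxyl groups may be poorly discriminated. Acetal formation at O2 instead of O6 would carry material into the 6-substituted flavonol series. The fallback differentiates the two oxygens before the rearrangement, while the ring is still symmetric. It sets out from 19. One equivalent of MOMCl with i-Pr2NEt should give 1-{2-hydroxy-6-(methoxymethoxy)-4-[(3-methylbut-2-en-1-yl)oxy]phenyl}ethanone F6. The thermal Claisen rearrangement (PhNEt2, 185 °C) is expected to go to the carbon between the chelated OH and the ether oxygen, as in 2-hydroxy-4-allyloxyacetophenones. It should give 1-[2,4-dihydroxy-6-(methoxymethoxy)-3-(2-methylbut-3-en-2-yl)phenyl]ethanone F7. One equivalent of MOMCl on the free, non-chelated 4-OH comes back to the route at 22.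

**Further compounds**
F1 | step 7 | methyl 8-(methoxymethoxy)-2,2-dimethylchromane-6-carboxylate | COC(=O)c1cc(OCOC)c2OC(C)(C)CCc2c1
F2 | step 7 | methyl 5-iodo-8-(methoxymethoxy)-2,2-dimethylchromane-6-carboxylate | COC(=O)c1cc(OCOC)c2OC(C)(C)CCc2c1I
F3 | step 14 | (E)-chalcone 23 with the 2'-OH protected as MOM ether (tetra-MOM chalcone) | C=CC(C)(C)c1c(OCOC)cc(OCOC)c(C(=O)/C=C/c2cc(OCOC)c3OC(C)(C)CCc3c2CC=C(C)C)c1OCOC
F4 | step 14 | trans-epoxide of F3 (racemic, one enantiomer drawn) | C=CC(C)(C)c1c(OCOC)cc(OCOC)c(C(=O)[C@@H]2O[C@H]2c3cc(OCOC)c4OC(C)(C)CCc4c3CC=C(C)C)c1OCOC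
F5 | step 14 | trans-2,3-dihydro-Broussoflavonol E (2R*,3R*, racemic, one enantiomer drawn) | CC(C)=CCc1c2CCC(C)(C)Oc2c(O)cc1[C@@H]3[C@H](C(=O)c4c(O)cc(O)c(C(C)(C)C=C)c4O3)O
F6 | step 12 | 1-{2-hydroxy-6-(methoxymethoxy)-4-[(3-methylbut-2-en-1-yl)oxy]phenyl}ethanone | CC(=O)c1c(O)cc(OCC=C(C)C)cc1OCOC
F7 | step 12 | 1-[2,4-dihydroxy-6-(methoxymethoxy)-3-(2-methylbut-3-en-2-yl)phenyl]ethanone | CC(=O)c1c(OCOC)cc(O)c(C(C)(C)C=C)c1O
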